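## The problem

The target **12** is a flavonol. A benzene ring (ring A) is fused to a 4-pyranone (ring C) that carries the 3,4-dimethoxyphenyl group (ring B) on C2, an enolic hydroxyl on C3 and the carbonyl at C4, and ring A bears a prenyl ether on C7. The molecule has no stereocentre, so nothing has to be controlled in space and any sp3 centre met on the way is temporary. The tasks are regiochemical and redox ones: the aryl group must end on C2 and the oxygen on C3, the ring A ether must sit para to the carbon that bears C4, and ring C must reach the level of an enol double bond next to a ketone. The prenyl ether is the fragile group: its trisubstituted alkene reacts with electrophilic oxidants, halogens and hydrogen over a metal, and its allylic C–O bond ionizes in acid and rearranges on strong heating. A late prenylation would also have to distinguish the 7-hydroxyl from the 3-hydroxyl, which argues for placing the prenyl group before ring C exists. The route is made short by the atom pattern O1–C8a–C4a–C4, which is that of a salicylaldehyde, and by the C2–C3 unit, which carries an aryl group on one carbon and a heteroatom on the other and so maps onto a β-nitrostyrene whose nitro group marks C3 for exchange against oxygen.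

## Retrosynthesis

**From 12 to nitrochromene 9.** No skeletal bond is cut. The C3–OH and C4=O of **12** are traced back to the C3–NO2 and C4–H of 2-(3,4-dimethoxyphenyl)-7-(prenyloxy)-3-nitro-2H-chromene **9**. Flavonol **12** is the enol of a 3,4-dione, which lies two electrons above the ring C acyloin **11**. Acyloin **11** is what the α-nitro epoxide **10** gives when an oxygen nucleophile opens it at C4 and nitrite leaves from C3, and **10** is the product of nucleophilic epoxidation of the nitroalkene of **9**. The neighbouring choice, hydroxylating C3 of a finished flavone, needs strong base or an electrophilic oxidant that the prenyl alkene would not tolerate. The nitro route asks only for alkaline hydrogen peroxide, a nucleophilic oxidant that ignores an electron-rich alkene. Precursor **9** has neither the carbonyl nor the enol. The forward reaction must epoxidize faster than hydroxide reverses the ring formation, and must stop at the flavonol.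

**From 9 to salicylaldehyde 3 and nitrostyrene 6.** The bonds O1–C2 and C3–C4 are cut. Cutting C4–C4a instead would call for a Lewis-acid acylation of an electron-rich arene, which raises an ortho/para question and endangers the prenyl ether. Cutting O1–C8a would need an aryl–oxygen coupling. The chosen cut follows the natural polarity of both partners: phenoxide oxygen to the β-carbon of the nitroalkene, nitronate carbon to the aldehyde. It divides **9** into 2-hydroxy-4-(prenyloxy)benzaldehyde **3** and (E)-3,4-dimethoxy-β-nitrostyrene **6**, each one step from commerce. The forward reaction must form both bonds and dehydrate under conditions no harsher than an amine base.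

**From 3 to 2,4-dihydroxybenzaldehyde 1 and prenyl bromide 2.** The prenyl O–C bond is cut. At this stage the two hydroxyls differ sharply: the 2-hydroxyl is chelated to the aldehyde and less acidic, while the 4-hydroxyl is free and para to the carbonyl. All later steps are basic or nucleophilic, so the ether can be carried from the start. The forward reaction must give mono-O-alkylation at the 4-position.

**From 6 to 3,4-dimethoxybenzaldehyde 4 and nitromethane 5.** The alkene C=C is cut by a Henry condensation. Both starting materials are bulk chemicals, and the forward reaction only has to give the E-alkene, which is the stable isomer.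

## Roads not taken

Alternative 1: Ring C is cut at C4–C4a and O1–C8a, so that C2, C3 and C4 with their oxygen atoms come from an acylketene and ring A arrives as a non-aromatic six-membered ring. In the forward sense, heating the dioxinone **A1** would release the α-benzyloxy aroylketene **A2**. This would add across the silyl enol ether double bond of the siloxydiene **A3**, and loss of the silyloxy group would give the dihydrochromenone **A4**.
- Merits: the pyranone forms with the C3 oxygen and C4 carbonyl at their final level, the regiochemistry follows from ketene and enol ether polarity, and the medium is neutral.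
- Weak points: ring A, a resorcinol-type benzene ring that can be bought, has to be built and then dehydrogenated. **A1** is itself a multistep compound. **A3** offers the ketene a second electron-rich double bond and a diene, so periselectivity is not assured. Both oxygens arrive as benzyl ethers, whose hydrogenolysis the prenyl alkene would not survive, so the prenyl group would go on last and the 7-hydroxyl would have to be alkylated beside the 3-hydroxyl.
- Comparison: this road is better in needing no oxidation of a finished skeleton and in installing the C3 oxygen directly instead of by a nitro-to-oxygen exchange. The chosen plan sets against this about half the step count, no protecting group and a purchased ring A.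

Alternative 2: The cut is O1–C2 together with the C3–O bond, and ring C is grown from a five-membered ring. The Z-aurone **A5** would take up bromine across its benzylidene double bond to give the dibromide **A6**. Aqueous KOH would open this to a phenoxide 1,2-diketone that recloses on the benzylic carbon and expands the ring to the 3,7-dihydroxyflavone **A7** (Auwers synthesis).
- Merits: classical, cheap and short. The bromine atoms supply the oxidation level, so no peroxide is needed, and **A7** would be a branching point for other 7-ethers.
- Weak points: bromine must choose the exocyclic alkene over two strongly activated arenes, the veratryl ring and a ring A with a free phenol. The prenyl alkene cannot be present during bromination, so the target needs a final 7-O-prenylation of **A7** beside the 3-hydroxyl. The hot alkaline step can partly return aurone by dehydrobromination.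
- Comparison: in step count this road is about equal to the chosen plan, and its last alkylation is probably workable because the 7-hydroxyl is the more acidic. The chosen plan sets against it the absence of electrophilic halogen near electron-rich rings and a prenyl group placed in step 1, where chelation decides between the two hydroxyls.

Alternative 3: C3–C4 is cut, with a temporary O–C2 bond, and the ring C carbons are held as an isoxazole. The nitrile oxide **A8** would add to the α-alkoxy enamine **A9** with carbon bonding to the enamine β-carbon and oxygen to the amine-bearing carbon. Loss of the secondary amine from the isoxazoline would give the isoxazole **A10**. Reductive N–O cleavage, hydrolysis to the 2-alkoxy-1,3-diketone, and acid removal of both methoxymethyl groups with cyclodehydration would follow.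
- Merits: the regiochemistry is fixed by the cycloaddition, the two aryl halves are joined convergently, and all ring C oxygens are present before the ring closes, so no final oxidation is needed. The prenyl group is carried from the start.
- Weak points: the closing acid step removes acetal protecting groups in the presence of an acid-labile prenyl aryl ether. Generating **A8** by chlorination of an oxime exposes the prenyl alkene and an electron-rich ring to an electrophilic halogen source. Hydrogenolytic N–O cleavage is excluded by the alkene, so a metal carbonyl such as Mo(CO)6 or a low-valent metal reagent would be needed. The longest line is roughly twice that of the chosen plan.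
- Comparison: this road is superior in avoiding any oxidation at the end and in its modularity. The chosen plan sets against it four steps, no protecting groups and no acid anywhere.

Key step: step 3

Remark on the chemistry: the sp3 centres at C2, C3 and C4 in compounds **7**–**11** are all removed on the way to **12**. These compounds are racemic (**8**, **10** and **11** as diastereomer mixtures) and are written without configuration.

## Route

Step 1
Reactants: 1 2,4-dihydroxybenzaldehyde; 2 1-bromo-3-methylbut-2-ene (prenyl bromide)
Product: 3 2-hydroxy-4-[(3-methylbut-2-en-1-yl)oxy]benzaldehyde
Conditions: 2 (1.05 equiv), CsHCO3 (1.5 equiv), MeCN, 60 °C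
Reagents that add atoms: none
Why: Williamson ether synthesis. The weak bicarbonate base ionizes only the free, more acidic 4-hydroxyl (para to the aldehyde), while the 2-hydroxyl stays locked in its hydrogen bond to the carbonyl, so SN2 attack on the primary allylic bromide should give the 4-monoether.

Step 2
Reactants: 4 3,4-dimethoxybenzaldehyde; 5 nitromethane
Product: 6 1,2-dimethoxy-4-[(E)-2-nitroethenyl]benzene
Conditions: MeNO2 (5 equiv), NH4OAc (0.3 equiv), AcOH, 100 °C
Reagents that add atoms: none
Why: Henry (nitroaldol) condensation with dehydration in the same pot. The conjugated E-nitroalkene is the thermodynamic product and should crystallize from the cooled mixture.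

Step 3
Reactants: 3 2-hydroxy-4-[(3-methylbut-2-en-1-yl)oxy]benzaldehyde; 6 1,2-dimethoxy-4-[(E)-2-nitroethenyl]benzene
Product: 9 2-(3,4-dimethoxyphenyl)-7-[(3-methylbut-2-en-1-yl)oxy]-3-nitro-2H-chromene (racemic), via oxa-Michael adduct 7 (not isolated), via 4-hydroxy-3-nitrochromane 8 (not isolated)
Conditions: 6 (1.2 equiv), DABCO (0.5 equiv), MeCN (1 M), 50 °C
Reagents that add atoms: none
Why: DABCO deprotonates the chelated phenol of 3, and the phenoxide adds to the β-carbon of nitroalkene 6 (oxa-Michael) to give 7 as its nitronate, with the O1–C2 bond in place. The nitronate carbon then attacks the ortho aldehyde in a favoured 6-(enolexo)-exo-trig nitroaldol (Henry) closure that forms C3–C4 and ring C as nitrochromanol 8. E1cB loss of water from 8 gives the nitroalkene conjugated with ring A, which makes the otherwise reversible sequence irreversible. The closest known reaction type is the tertiary-amine-catalysed oxa-Michael/Henry/dehydration annulation of salicylaldehydes with β-nitrostyrenes to 2-aryl-3-nitro-2H-chromenes. The only stereocentre of 9, C2, is set without control in the conjugate addition and is carried as a racemate because it becomes sp2 in step 4; the centres at C3 and C4 of 8 vanish on dehydration. The step needs regioselectivity, and the polarity of the nitroalkene secures it: oxygen can bond only to the aryl-bearing β-carbon and the nitronate carbon only to the aldehyde carbon, so the aryl group ends at C2 and nitrogen at C3. It also needs chemoselectivity, which follows because the prenyl ether offers an amine base no electrophilic or acidic site. Both partners are electron-rich, so high concentration, a slight excess of 6 and gentle heating are used to keep the annulation ahead of amine-induced oligomerization of 6.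

Step 4
Reactants: 9 2-(3,4-dimethoxyphenyl)-7-[(3-methylbut-2-en-1-yl)oxy]-3-nitro-2H-chromene
Product: 12 2-(3,4-dimethoxyphenyl)-3-hydroxy-7-[(3-methylbut-2-en-1-yl)oxy]-4H-chromen-4-one, via nitro epoxide 10 (not isolated), via ring C acyloin 11 (not isolated)
Conditions: 30% aq H2O2 (5 equiv), 2 M aq NaOH (3 equiv), MeOH/THF, 0 °C to rt
Reagents that add atoms: hydrogen peroxide, OO; sodium hydroxide, [Na+].[OH-]
Why: Hydroperoxide adds to C4 of the nitroalkene and the nitronate closes onto the O–O bond (Weitz–Scheffer nucleophilic epoxidation) to give 10; hydroxide opens the oxirane at the benzylic C4 and the C3 nitro alkoxide expels nitrite to give acyloin 11. Alkaline peroxide then oxidizes 11 through its enediolate, as in the last stage of the Algar–Flynn–Oyamada reaction, and 12 forms as its enolate. The conversion of 2-aryl-3-nitro-2H-chromenes into flavonols by alkaline peroxide is a known reaction type, and the nucleophilic oxidant should leave the electron-rich prenyl alkene alone.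

## Compound list

1 | 2,4-dihydroxybenzaldehyde | O=Cc1ccc(O)cc1O | starting material
2 | 1-bromo-3-methylbut-2-ene (prenyl bromide) | CC(C)=CCBr | starting material
3 | 2-hydroxy-4-[(3-methylbut-2-en-1-yl)oxy]benzaldehyde | CC(C)=CCOc1ccc(C=O)c(O)c1 | intermediate
4 | 3,4-dimethoxybenzaldehyde | COc1ccc(C=O)cc1OC | starting material
5 | nitromethane | C[N+](=O)[O-] | starting material
6 | 1,2-dimethoxy-4-[(E)-2-nitroethenyl]benzene | COc1ccc(/C=C/[N+](=O)[O-])cc1OC | intermediate
7 | 2-[1-(3,4-dimethoxyphenyl)-2-nitroethoxy]-4-[(3-methylbut-2-en-1-yl)oxy]benzaldehyde (racemic; formed as its nitronate) | COc1ccc(C(C[N+](=O)[O-])Oc2cc(OCC=C(C)C)ccc2C=O)cc1OC | intermediate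
8 | 2-(3,4-dimethoxyphenyl)-7-[(3-methylbut-2-en-1-yl)oxy]-3-nitro-3,4-dihydro-2H-chromen-4-ol (racemic, diastereomer mixture) | COc1ccc(C2Oc3cc(OCC=C(C)C)ccc3C(O)C2[N+](=O)[O-])cc1OC | intermediate
9 | 2-(3,4-dimethoxyphenyl)-7-[(3-methylbut-2-en-1-yl)oxy]-3-nitro-2H-chromene (racemic) | COc1ccc(C2Oc3cc(OCC=C(C)C)ccc3C=C2[N+](=O)[O-])cc1OC | intermediate
10 | 3,4-epoxy-2-(3,4-dimethoxyphenyl)-7-[(3-methylbut-2-en-1-yl)oxy]-3-nitrochromane, i.e. 2-(3,4-dimethoxyphenyl)-5-[(3-methylbut-2-en-1-yl)oxy]-1a-nitro-1a,7b-dihydro-2H-oxireno[2,3-c]chromene (racemic, diastereomer mixture) | COc1ccc(C2Oc3cc(OCC=C(C)C)ccc3C3OC23[N+](=O)[O-])cc1OC | intermediate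
11 | 2-(3,4-dimethoxyphenyl)-4-hydroxy-7-[(3-methylbut-2-en-1-yl)oxy]-2H-chromen-3(4H)-one (racemic, diastereomer mixture) | COc1ccc(C2Oc3cc(OCC=C(C)C)ccc3C(O)C2=O)cc1OC | intermediate
12 | 2-(3,4-dimethoxyphenyl)-3-hydroxy-7-[(3-methylbut-2-en-1-yl)oxy]-4H-chromen-4-one | COc1ccc(-c2oc3cc(OCC=C(C)C)ccc3c(=O)c2O)cc1OC | target

## Step count and risks

Total step count: 4. Longest linear sequence: 3 steps (1 → 3 → 9 → 12; the branch 4 → 6 joins at step 3).

**Step 3 (key step).** The most likely failure is a slow, reversible conjugate addition. The aldehyde is deactivated by its para alkoxy group and the nitroalkene by its two methoxy groups, so amine-induced oligomerization of the nitroalkene may outrun ring closure, or the sequence may stall before dehydration. The fallback raises the electrophilicity of the carbonyl partner.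
- Setting out from **3**, the aldehyde is condensed with 4-methylbenzenesulfonamide (pyrrolidine cat., 4 Å MS, CH2Cl2, 40 °C) to the imine N-[(E)-{2-hydroxy-4-[(3-methylbut-2-en-1-yl)oxy]phenyl}methylidene]-4-methylbenzenesulfonamide F1.
- F1 and **6** are joined with DABCO in the known oxa-Michael/aza-Henry sequence of salicyl N-sulfonyl imines with nitroalkenes. This gives the sulfonamide N-{2-(3,4-dimethoxyphenyl)-7-[(3-methylbut-2-en-1-yl)oxy]-3-nitro-3,4-dihydro-2H-chromen-4-yl}-4-methylbenzenesulfonamide F2.
- F2 loses 4-methylbenzenesulfonamide on warming with K2CO3 in MeCN, and the route is rejoined at **9**.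

**Step 4.** Three processes threaten the cascade. Hydroxide rather than hydroperoxide may add to C4, and retro-Henry and retro-oxa-Michael fragmentation then undo ring C. Peroxide may attack the dione tautomer and cleave the C3–C4 bond. The last oxidation may be incomplete and leave material at the acyloin level. The fallback separates the stages and removes peroxide from the final oxidation.
- Setting out from **9**, the epoxidation is run with a small excess of H2O2 and NaOH at 0 °C for a short time, and the nitro epoxide **10** is isolated by extraction.
- **10** is solvolysed in aqueous THF buffered with NaHCO3 to the acyloin **11**.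
- **11** is oxidized at its benzylic carbinol with activated MnO2 in CH2Cl2 at room temperature. The resulting dione enolizes, and the route is rejoined at **12**.
- This fallback passes only through compounds already in the list (entry F0).

**Step 1.** The risk is loss of site selectivity: alkylation of the chelated 2-hydroxyl as well, or C-prenylation of the electron-rich ring by the reactive allylic bromide. The fallback changes the electrophile. Setting out from **1**, a Mitsunobu reaction with 3-methylbut-2-en-1-ol (PPh3, DIAD, THF, 0 °C) engages the more acidic, non-chelated 4-hydroxyl under neutral conditions, where no free phenoxide is present to alkylate on carbon. It returns to the route at **3** without any new intermediate (entry F0).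

## Further compounds

F1 | step 3 | N-[(E)-{2-hydroxy-4-[(3-methylbut-2-en-1-yl)oxy]phenyl}methylidene]-4-methylbenzenesulfonamide | CC(C)=CCOc1ccc(/C=N/S(=O)(=O)c2ccc(C)cc2)c(O)c1
F2 | step 3 | N-{2-(3,4-dimethoxyphenyl)-7-[(3-methylbut-2-en-1-yl)oxy]-3-nitro-3,4-dihydro-2H-chromen-4-yl}-4-methylbenzenesulfonamide (racemic, diastereomer mixture) | COc1ccc(C2Oc3cc(OCC=C(C)C)ccc3C(NS(=O)(=O)c3ccc(C)cc3)C2[N+](=O)[O-])cc1OC
F0 | step 4 | none | none
F0 | step 1 | none | none
A1 | alternative 1 | 5-(benzyloxy)-6-(3,4-dimethoxyphenyl)-2,2-dimethyl-4H-1,3-dioxin-4-one | COc1ccc(C2=C(OCc3ccccc3)C(=O)OC(C)(C)O2)cc1OC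
A2 | alternative 1 | 2-(benzyloxy)-3-(3,4-dimethoxyphenyl)-3-oxoprop-1-en-1-one (acylketene) | COc1ccc(C(=O)C(OCc2ccccc2)=C=O)cc1OC
A3 | alternative 1 | {[5-(benzyloxy)cyclohexa-1,5-dien-1-yl]oxy}(tert-butyl)dimethylsilane | CC(C)(C)[Si](C)(C)OC1=CCCC(OCc2ccccc2)=C1
A4 | alternative 1 | 3,7-bis(benzyloxy)-2-(3,4-dimethoxyphenyl)-5,6-dihydro-4H-chromen-4-one | COc1ccc(C2=C(OCc3ccccc3)C(=O)C3=C(C=C(OCc4ccccc4)CC3)O2)cc1OC
A5 | alternative 2 | (2Z)-2-[(3,4-dimethoxyphenyl)methylidene]-6-hydroxy-1-benzofuran-3(2H)-one | COc1ccc(/C=C2\Oc3cc(O)ccc3C2=O)cc1OC
A6 | alternative 2 | 2-bromo-2-[bromo(3,4-dimethoxyphenyl)methyl]-6-hydroxy-1-benzofuran-3(2H)-one (racemic) | COc1ccc(C(Br)C2(Br)Oc3cc(O)ccc3C2=O)cc1OC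
A7 | alternative 2 | 2-(3,4-dimethoxyphenyl)-3,7-dihydroxy-4H-chromen-4-one | COc1ccc(-c2oc3cc(O)ccc3c(=O)c2O)cc1OC
A8 | alternative 3 | 2-(methoxymethoxy)-4-[(3-methylbut-2-en-1-yl)oxy]benzonitrile oxide | COCOc1cc(OCC=C(C)C)ccc1C#[N+][O-]
A9 | alternative 3 | 1-[1-(3,4-dimethoxyphenyl)-2-(methoxymethoxy)ethenyl]pyrrolidine (alkene geometry not defined) | COCOC=C(N1CCCC1)c1ccc(OC)c(OC)c1
A10 | alternative 3 | 5-(3,4-dimethoxyphenyl)-4-(methoxymethoxy)-3-{2-(methoxymethoxy)-4-[(3-methylbut-2-en-1-yl)oxy]phenyl}-1,2-oxazole | COCOc1cc(OCC=C(C)C)ccc1-c1noc(-c2ccc(OC)c(OC)c2)c1OCOC
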